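- I began in a one-step world: free monomer loses the same share each day, so log c(free monomer) falls on a straight line.

| flask | free monomer | pre-initiator | remark | time |
|---|---|---|---|---|
| Wednesday's | 20 mM | 50 µM | run made earlier |  |
| flask | 10 mM | 50 µM |  | 15 d |

Wednesday's run (percent of the free monomer charged)

| time / d | free monomer / % | monomer in chains / % | uncatalysed product / % |
|---|---|---|---|
| 0.167 | 93.2 | 2.7 | 3.5 |
| 0.500 | 70.0 | 19.3 | 11.2 |
| 0.833 | 42.2 | 44.0 | 12.8 |
| 1.25 | 18.6 | 65.9 | 15.8 |
| 1.67 | 6.8 | 76.4 | 18.3 |
| 2.50 | 0.1 | 81.2 | 17.5 |
| 3.00 | 0 | 81.1 | 16.9 |

(standard deviation of a reading: 1 percentage point)

- what was read earlier has a scatter of 1 percentage point, one standard deviation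
- a reading or a percentage of monomer in chains counts all its forms, free or not
- the reaction counts as stopped when no species that holds the free monomer changes by six tenths of a point or more over the second half of the time

- at 15 d, what has stopped the reaction, if anything has (it is still moving / no working catalyst is left / all of the free monomer has reacted)
- part of the free monomer gone at 15 d
- the monomer in chains standing at 15 d, as a percentage of the free monomer charged
- the uncatalysed product standing at 15 d, as a percentage of the free monomer charged

- My first slope came from Wednesday's earliest uncatalysed product, 3.5% at 0.167 d, which gave 0.210 /d.
- But that reading carried a scatter of 1 percentage point, so I used the whole run. The area under Wednesday's free monomer curve was 0.829 d, and the late product stood near 17.6%, so the background constant was 0.212 /d.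
- I then counted background decades: the powers of ten by which the uncatalysed step by itself lowers c(free monomer), that is, the constant times the time over the natural logarithm of ten. For this flask they came to 1.38, which leaves 4.16%.
- But the constant was read at 20 mM. A second-order background at 10 mM would start at half that rate and slow as free monomer fell, so decades would not apply; with that starting rate, the second-order law would leave 38.6%.
- Then chains would have to finish the work. Wednesday's free monomer fell at 2.40 /d late in the run, ten times the background constant. I assumed the catalyst lasted, which the readings could not test.
- For the split, Wednesday's chains stood near 81.1%. If chains and background are both first order in free monomer, their ratio carries no c(free monomer), so the split holds.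
- But if forming the catalyst needs monomer, growth comes later and product rises. So I committed to free monomer gone, chains near 81.1%, and product slightly above 17.6%.
- The forecast said all of the free monomer has reacted, 100% gone, chains 79% and product 21%, a product share above mine, holding that “even the background alone nearly consumes the monomer”.
- The flask gave all of the free monomer has reacted, 100% gone, chains 80.8% and product 19.2%.

    free monomer + initiator → living end + monomer in chains (k = 49.0 /M/h)
    free monomer + living end → monomer in chains + living end, rate k2*[living end]*[free monomer] (k = 3500 /M/h)
    free monomer → uncatalysed product (k = 0.00930 /h)
    pre-initiator → initiator (k = 0.0260 /h)
    crystals ⇌ monomer in chains, rate k5*(cs5 - [monomer in chains]) while solid is left; crystals form when [monomer in chains] > cs5 (solubility = 0.140 mM, k = 52.0 /h)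

- This flask had come to rest: free monomer, the limiting reagent, stood at 0% at 15 d, and the largest move over the second half of the time was 0 points. The constant in the scheme gave 1.45 background decades for this flask, against my 1.38. Ten times the time offered 14.5, but free monomer had none to give: at 150 d, chains stood at 80.8% and product at 19.2%. A neighbour flask with 0.012 mM of pre-initiator had the same 1.45 decades, which by themselves leave 3.55%; it ended with 0% free monomer and 35.6% product.

The data were computed with made-up constants; noise was put on by code.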